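The numbers in the tables stem from a simulated flask on assumed constants, noise included.

In a one-step world I would draw a line through the first readings and read the end off it, but in this flask that line has to stop somewhere.

| flask | substrate | first nucleophile | second nucleophile | capture agent | remark | time |
|---|---|---|---|---|---|---|
| Wednesday's | 0.71 M | 2.13 M | 0.426 M | 0.32 M | run made earlier |  |
| flask | 0.71 M | 2.13 M | 0.426 M | 0.213 M |  | 15 d |

Wednesday's run (percent of the substrate charged)

| time / d | target / % | other capture product / % |
|---|---|---|
| 0.500 | 2.4 | 3.9 |
| 1.04 | 2.2 | 8.1 |
| 1.67 | 0 | 14.2 |
| 2.08 | 1.6 | 17.4 |
| 2.50 | 0 | 18.3 |
| 3.00 | 2.3 | 22.2 |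

(standard deviation of a reading: 1 percentage point)

- share of target in target plus other capture product at 5.0 h
- share of target in target plus other capture product at 15 d
- which of target and other capture product there is more of at 15 d

- no earlier run changes the charge of capture agent; that part of a forecast is a guess

In Wednesday's run the target readings scatter around 1.42% without rising, while other capture product climbs at a rate v of 0.0740 d⁻¹, as a fraction of the substrate charge. Carried straight to 15 d, v gives 111%, more than was charged.

So I solve two extreme flasks, with target held flat. In the first, each other capture product consumes one capture agent, so it stops at 30.0% of the substrate charge and the late share of target is 4.52%. In the second, capture agent stands aside and second nucleophile is the limiting reagent, allowing 60.0%. Here I go round again and let the rate fall as second nucleophile is spent. My depletion time θ is that allowance divided by v, here 8.11 d. The allowance times 1 minus exp(−t/θ) gives 50.6% and a share of 2.73%. Wednesday's run does not change the charge of capture agent, so it leaves the choice of extreme open, and I expect a share between the two. At 5.0 h v gives 1.54%, under either cap, and a share of 47.9%, loosely.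

The forecast gives 35% (12% to 60%), 6% (2% to 25%) and other capture product ahead, holding that “total capture products cap near 30 %”.

The flask gives 39.9% and 1.40%, with other capture product ahead.

    substrate ⇌ open intermediate (K = 0.0320, k = 0.0260 h⁻¹)
    first nucleophile + open intermediate ⇌ target (K = 0.240 M⁻¹, k = 0.150 M⁻¹ h⁻¹)
    second nucleophile + open intermediate → other capture product (k = 0.410 M⁻¹ h⁻¹)
    open intermediate + capture agent → trapped intermediate (k = 0.0110 M⁻¹ h⁻¹)

At 3.21 d the open intermediate has a half-life of 0.27 d towards second nucleophile against 12 d towards capture agent. At 15.0 d the flask keeps 95% of its capture agent and holds 50.7% of other capture product, while target has fallen from 1.17% at 1.50 d to 0.721%. In a neighbour flask, charged like this one except for 0.11 M of second nucleophile, I let the rate follow that charge, which leaves θ at 8.11 d and gives 13.1% of other capture product at 15 d; that neighbour flask holds 14.5%.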